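The constants of the steps are unknown to me, so I look for one number the runs can give without them: the exchange count n, the exchanges delivered per complex charged over the whole life of the incoming ligand.

| flask | starting complex | incoming ligand | remark | time |
|---|---|---|---|---|
| south-west | 0.0034 M | 0.026 M | run made earlier |  |
| north | 0.069 M | 0.026 M | run made earlier |  |
| epsilon | 0.0050 M | 0.0260 M |  | 10 h |
| eta | 0.010 M | 0.0260 M |  | 10 h |
| theta | 0.020 M | 0.0260 M |  | 10 h |
| zeta | 0.040 M | 0.0260 M |  | 10 h |
| gamma | 0.080 M | 0.0260 M |  | 10 h |

- south-west (time / h: complex with three exchanged / %, starting complex / %): 1.33: 46.1, 11.2; 3.00: 53.3, 5.7; 4.00: 54.6, 5.1; 6.00: 54.9, 4.6; 8.00: 54.0, 1.3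
- north (time / h: complex with three exchanged / %, starting complex / %): 1.33: 0, 44.4; 3.00: 1.2, 37.1; 4.00: 1.1, 39.3; 6.00: 1.1, 38.0; 8.00: 0, 38.5

(each reading ± 1 percentage point)

- what was read earlier has a scatter of 1 percentage point, one standard deviation
- reactions considered so far: leaving ligand + starting complex -> side product; complex with one exchanged + incoming ligand -> leaving ligand + complex with two exchanged; starting complex + incoming ligand -> leaving ligand + complex with one exchanged; incoming ligand -> decomposed reagent; complex with two exchanged + incoming ligand -> leaving ligand + complex with three exchanged
- "hardly changes" means that all values lie within two and a half points (for a concentration: within two and a half percent of the largest)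

* [complex with three exchanged] at the end for epsilon, eta, theta, zeta, gamma, in this order
* the course of these numbers from the first flask to the last (hardly changes / falls all the way / rises all the way / rises, then falls / falls, then rises)

Does the ligand stop the exchange? In the north run starting complex reads 37.1% at 3.00 h and 38.5% at 8.00 h, so exchange stops with starting complex present, and I take the incoming ligand to be lost partly by decay.

How does it divide? I replace the falling complex curve by its charge, which makes capture pseudo-first-order in ligand and fixes its share against decay. The inverse of n is then c + w, where c is the complex charged per ligand charged and w is the decay constant over the capture constant times the ligand charge, which holds for this ligand charge.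

What is w? Starting complex is a poor gauge of n, because leaving ligand consumes it too, so its reading counts more than the complexes never struck; complex with three exchanged is consumed by no reaction considered, so I read n from that. If exchanges strike at random, the number of strikes on a complex is Poisson with mean n, so the south-west reading of 54.9% at 6.00 h, taken as the fraction struck at least 3 times and solved by one Newton step from n = 3, gives n = 2.88, and the waste term is w = 0.217.

For north the rule gives n = 0.348, and a fraction struck at least 3 times of 0.542%, within the scatter of its readings, 1.2% at most.

That fraction times the charge gives my row:

- epsilon, n = 2.44: 0.00221 M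
- eta: 0.00233 M
- theta: 0.00166 M
- zeta: 8.09 × 10⁻⁴ M
- gamma, n = 0.304: 2.98 × 10⁻⁴ M

My peak is eta, higher than its neighbours.

The forecast reads 0.0026 M, 0.0033 M, 0.0025 M, 0.0011 M, 4.000 × 10⁻⁴ M, a course that rises, then falls, above mine at eta, on the ground that “The final amount should therefore peak near 0.01 M charge, then fall.”

The flasks give 0.00229 M, 0.00275 M, 0.00236 M, 0.00142 M, 6.21 × 10⁻⁴ M: rises, then falls, with eta higher than its neighbours.

    leaving ligand + starting complex → side product (k = 0.00990 /M/s)
    complex with one exchanged + incoming ligand → leaving ligand + complex with two exchanged (k = 0.0450 /M/s)
    starting complex + incoming ligand → leaving ligand + complex with one exchanged (k = 0.0420 /M/s)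
    incoming ligand → decomposed reagent (k = 3.60 × 10⁻⁴ /s)
    complex with two exchanged + incoming ligand → leaving ligand + complex with three exchanged (k = 0.100 /M/s)

In epsilon the decay of incoming ligand starts at 1.7 times the rate of the first exchange, and with incoming ligand at 0% after 10.0 h, the ligand not decomposed makes 1.87 exchanges per complex charged, against 2.44 from my rule. In gamma, where incoming ligand is the limiting reagent at 0% with 45.8% of the starting complex standing, the same balance gives 0.294 against 0.304.

The numbers in the tables are simulated from invented constants; scatter was added.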